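The route rests on disconnecting the upper pyran ring at O1–C8a and C4–C4a, so that the upper catechol ring A is delivered as 2-fluoro-3,4-bis(benzyloxy)phenyllithium, a regiodefined 1,2-dipole. Its partner is the (αR,βS)-epoxide of a chalcone whose carbonyl already sits on C6 of the finished lower flavan. In one operation the aryllithium adds to the ketone (C4–C4a), the new alkoxide undergoes Payne rearrangement, which shifts the epoxide to C3–C4 and frees O1 on C2, and O1 displaces fluoride (O1–C8a). The step exploits the ortho C4a/C8a pair of ring A and the vicinal O1/O3 oxygens of ring C; hydride then opens the C3–C4 epoxide to set the 3,4-cis triarylmethine.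

Key step: step 13

Remark: locants are flavan locants; plain locants (O1, C2 … C8a) belong to the upper unit and primed ones to the lower unit; Bn = benzyl. Compounds 1, 4, 5, 7 and 16 and the catalyst poly-L-leucine are taken as commercial.

Step 1
Reactants: 1 3-fluorocatechol (3-fluorobenzene-1,2-diol)
Product: 2 1,2-bis(benzyloxy)-3-fluorobenzene
Conditions: BnBr, K2CO3, DMF, 60 °C
Reagents that add atoms: benzyl bromide, BrCc1ccccc1
Why: Williamson ether synthesis: both phenoxides of the catechol are benzylated under K2CO3 in DMF and no stereocentre is involved.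

Step 2
Reactants: 2 1,2-bis(benzyloxy)-3-fluorobenzene
Product: 3 1,2-bis(benzyloxy)-4-bromo-3-fluorobenzene
Conditions: NBS, MeCN, 0 °C to rt
Reagents that add atoms: N-bromosuccinimide, O=C1CCC(=O)N1Br
Why: Electrophilic aromatic bromination should go para to the unhindered 1-benzyloxy group (the position next to fluorine), because the 2-benzyloxy group is twisted out of conjugation by its two ortho neighbours and its para position is deactivated by the meta fluorine.

Step 3
Reactants: 4 (S)-4-benzyl-1,3-oxazolidin-2-one; 5 benzyloxyacetyl chloride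
Product: 6 (S)-4-benzyl-3-[(benzyloxy)acetyl]-1,3-oxazolidin-2-one
Conditions: n-BuLi, THF, −78 °C; then 5, −78 to 0 °C
Reagents that add atoms: none
Why: N-Acylation of the lithiated oxazolidinone by the acid chloride (nucleophilic acyl substitution) gives the Evans glycolate imide without touching the auxiliary stereocentre.

Step 4
Reactants: 6 (S)-4-benzyl-3-[(benzyloxy)acetyl]-1,3-oxazolidin-2-one; 7 4-(benzyloxy)benzaldehyde
Product: 8 (S)-4-benzyl-3-[(2S,3R)-2-(benzyloxy)-3-[4-(benzyloxy)phenyl]-3-hydroxypropanoyl]-1,3-oxazolidin-2-one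
Conditions: Bu2BOTf, i-Pr2NEt, CH2Cl2, −78 to 0 °C; 7, −78 to 0 °C; pH 7 buffer, MeOH, H2O2, 0 °C
Reagents that add atoms: none
Why: Evans syn aldol reaction: the Z-dibutylboron enolate reacts through a Zimmerman–Traxler chair on the face away from the 4-benzyl group of the auxiliary, which sets the future C3' and C2' as the (2S,3R) syn pair needed for a 2,3-cis flavan.

Step 5
Reactants: 8 the syn aldol imide
Product: 9 (2S,3R)-2-(benzyloxy)-3-[4-(benzyloxy)phenyl]-3-hydroxy-N-methoxy-N-methylpropanamide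
Conditions: MeONHMe·HCl, AlMe3, CH2Cl2, −20 to 0 °C; aq. KNaC4H4O6
Reagents that add atoms: N,O-dimethylhydroxylamine hydrochloride, CNOC.Cl
Why: Aluminium amide aminolysis of the imide (Weinreb amide formation), assisted by the aluminium alkoxide of the free β-hydroxyl, cleaves the auxiliary without epimerisation.

Step 6
Reactants: 3 1,2-bis(benzyloxy)-4-bromo-3-fluorobenzene; 9 the Weinreb amide
Product: 11 (2S,3R)-1-[3,4-bis(benzyloxy)-2-fluorophenyl]-2-(benzyloxy)-3-[4-(benzyloxy)phenyl]-3-hydroxypropan-1-one, via arylmagnesium chloride 10 (not isolated)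
Conditions: 3 (1.3 equiv), i-PrMgCl·LiCl (1.3 equiv), THF, −15 to 0 °C; 9 pretreated with i-PrMgCl (1.0 equiv), THF, −20 °C; then combined, −20 to 0 °C; aq. NH4Cl
Reagents that add atoms: none
Why: Bromine–magnesium exchange with i-PrMgCl·LiCl, helped by the ortho fluorine, gives the arylmagnesium chloride, which should not lose magnesium fluoride at or below 0 °C; the hydroxyl of 9 is masked beforehand as its magnesium alkoxide, and the aryl Grignard reagent adds to the Weinreb amide to a chelated tetrahedral intermediate that releases the ketone only on quenching (Weinreb ketone synthesis), so neither over-addition nor early fluoride displacement should occur.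

Step 7
Reactants: 11 the β-hydroxy ketone
Product: 12 (1S,2S,3R)-1-[3,4-bis(benzyloxy)-2-fluorophenyl]-2-(benzyloxy)-3-[4-(benzyloxy)phenyl]propane-1,3-diol (all-syn)
Conditions: Et2BOMe, THF/MeOH, −78 °C; NaBH4; AcOH, then MeOH azeotrope
Reagents that add atoms: none
Why: Narasaka–Prasad reduction: the β-hydroxy ketone is held in a six-membered diethylboron chelate and external hydride adds axially to give the 1,3-syn diol, which sets C4' (S) and completes the all-syn triad.

Step 8
Reactants: 12 the all-syn diol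
Product: 14 (2R,3R,4S)-3,4,7,8-tetrakis(benzyloxy)-2-[4-(benzyloxy)phenyl]chroman (2,3-cis-3,4-trans), via chroman-4-ol 13 (not isolated)
Conditions: KH (2.2 equiv), THF/DMPU, 0 to 60 °C; then BnBr, 0 °C to rt
Reagents that add atoms: benzyl bromide, BrCc1ccccc1
Why: Intramolecular SNAr: of the two potassium alkoxides only the one on the carbon bearing ring B can reach the C–F carbon through a six-membered transition state (the other would form a four-membered ring), so the pyran ring should close with retention at C2' to the 2,3-cis-3,4-trans chroman, and the remaining alkoxide is then benzylated in the same flask (Williamson ether synthesis).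

Step 9
Reactants: 14 the protected lower flavan
Product: 15 (2R,3R,4S)-3,4,7,8-tetrakis(benzyloxy)-2-[4-(benzyloxy)phenyl]-6-bromochroman
Conditions: NBS, CH2Cl2/MeCN, 0 °C
Reagents that add atoms: N-bromosuccinimide, O=C1CCC(=O)N1Br
Why: Electrophilic aromatic bromination at C6', the only ring A position that is ortho to the 7-benzyloxy group and para to the ring oxygen O1'.

Step 10
Reactants: 16 (E)-4-(benzyloxy)cinnamic acid
Product: 17 (E)-3-[4-(benzyloxy)phenyl]-N-methoxy-N-methylprop-2-enamide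
Conditions: CDI, CH2Cl2, rt; then MeONHMe·HCl
Reagents that add atoms: N,O-dimethylhydroxylamine hydrochloride, CNOC.Cl
Why: Amide coupling through the acyl imidazolide gives the Weinreb amide and leaves the E alkene untouched.

Step 11
Reactants: 15 the 6-bromo lower flavan; 17 the cinnamoyl Weinreb amide
Product: 19 (E)-3-[4-(benzyloxy)phenyl]-1-[(2R,3R,4S)-3,4,7,8-tetrakis(benzyloxy)-2-[4-(benzyloxy)phenyl]chroman-6-yl]prop-2-en-1-one, via aryllithium 18 (not isolated)
Conditions: n-BuLi, THF, −78 °C; then 17, −78 to −20 °C; aq. NH4Cl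
Reagents that add atoms: none
Why: Bromine–lithium exchange and 1,2-addition of the aryllithium to the unsaturated Weinreb amide (Weinreb ketone synthesis) should give the E-chalcone after collapse of the tetrahedral intermediate on work-up.

Step 12
Reactants: 19 the chalcone
Product: 20 [(2R,3S)-3-[4-(benzyloxy)phenyl]oxiran-2-yl][(2R,3R,4S)-3,4,7,8-tetrakis(benzyloxy)-2-[4-(benzyloxy)phenyl]chroman-6-yl]methanone (trans-epoxy ketone)
Conditions: poly-L-leucine, urea·H2O2, DBU, THF, rt
Reagents that add atoms: hydrogen peroxide (as its urea adduct), OO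
Why: Juliá–Colonna epoxidation: hydroperoxide adds in conjugate fashion inside the helical poly-L-leucine and closes to the trans-(2R,3S)-epoxy ketone, which fixes the future C2 as (S); because the lower unit is enantiopure the minor epoxide is a diastereomer and should be separable.

Step 13
Reactants: 20 the trans-epoxy ketone; 3 1,2-bis(benzyloxy)-4-bromo-3-fluorobenzene
Product: 24 (1aS,2S,7bS)-4,5-bis(benzyloxy)-2-[4-(benzyloxy)phenyl]-7b-[(2R,3R,4S)-3,4,7,8-tetrakis(benzyloxy)-2-[4-(benzyloxy)phenyl]chroman-6-yl]-1a,7b-dihydro-2H-oxireno[2,3-c]chromene (upper flavan with an α-face 3,4-epoxide trans to the 2-aryl group), via aryllithium 21 (not isolated), via tertiary alkoxide 22 (not isolated), via rearranged alkoxide 23 (not isolated)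
Conditions: 3, t-BuLi (2 equiv), THF, −78 °C; 20 in toluene, −78 °C; then KOt-Bu, DMPU, −78 to 50 °C; aq. NH4Cl
Reagents that add atoms: none
Why: Aryllithium 21, made by bromine–lithium exchange, adds 1,2 to the non-enolisable epoxy ketone to give tertiary alkoxide 22 (C4–C4a bond); with KOt-Bu/DMPU this alkoxide opens the adjacent epoxide from the back at C3 (Payne rearrangement), which shifts the oxirane to C3–C4 and frees the C2 alkoxide 23, and that oxygen displaces fluoride at C8a by intramolecular SNAr (O1–C8a bond). The closest known reactions are the chelation-controlled addition of organolithiums to α,β-epoxy ketones, the Payne rearrangement of 2,3-epoxy alkoxides and the alkoxide–fluoroarene SNAr closure of flavan pyran rings. The new oxirane closes 3-exo-tet and the pyran ring closes by addition–elimination at the arene through a six-membered transition state. C2 keeps the (S) centre of the epoxide, C3 is inverted in the Payne step (hence 2,3-trans), and C4 is fixed in the addition, where lithium holds C=O and the oxirane oxygen s-cis and the aryl group enters from the face of the α-hydrogen, away from oxirane carbon C2. Only this C4 epimer places the fluoroaryl ring cis to C2 on the new oxirane, so only it can cyclise; the tertiary oxygen could form only a four-membered ring and O3 is locked in the oxirane, so O1 alone attacks C8a. The step needs addition to outrun loss of LiF from 21 (secured at −78 °C) and SNAr at an electron-rich arene, which the potassium counter-ion, the dipolar solvent and the absence of an ortho hydrogen (no aryne path) support.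

Step 14
Reactants: 24 the epoxy chroman
Product: 25 (2S,3R,4S)-7,8-bis(benzyloxy)-2-[4-(benzyloxy)phenyl]-4-[(2R,3R,4S)-3,4,7,8-tetrakis(benzyloxy)-2-[4-(benzyloxy)phenyl]chroman-6-yl]chroman-3-ol (2β-aryl, 3α-OH, 4α-aryl)
Conditions: BH3·THF, LiBH4 (cat.), THF, 0 °C to rt; MeOH, aq. NaOH
Reagents that add atoms: none
Why: Borohydride-catalysed reductive opening of a trisubstituted aryl epoxide with borane: hydride should enter at the doubly benzylic C4 anti to the oxirane oxygen (inversion), which places H on the β face and the lower-unit aryl group cis to the 3-hydroxyl (3,4-cis, 4α) and leaves C3–O intact.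

Step 15
Reactants: 25 the octabenzyl ether
Product: 26 (2S,3R,4R)-2-(4-hydroxyphenyl)-4-[(2R,3R,4S)-3,4,7,8-tetrahydroxy-2-(4-hydroxyphenyl)chroman-6-yl]chromane-3,7,8-triol (target)
Conditions: H2 (1 atm), Pd(OH)2/C, THF/MeOH, rt
Reagents that add atoms: none
Why: Hydrogenolysis of the eight benzyl ethers over Pd(OH)2/C under neutral conditions should free all phenols and the lower 3,4-diol while the cyclic benzylic C2–O bonds, the triarylmethine and the secondary benzylic 4'-hydroxyl are kept.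

Compound list
1 | 3-fluorocatechol | Oc1cccc(F)c1O | starting material
2 | 1,2-bis(benzyloxy)-3-fluorobenzene | Fc1cccc(OCc2ccccc2)c1OCc1ccccc1 | intermediate
3 | 1,2-bis(benzyloxy)-4-bromo-3-fluorobenzene | Fc1c(Br)ccc(OCc2ccccc2)c1OCc1ccccc1 | intermediate
4 | (S)-4-benzyl-1,3-oxazolidin-2-one | O=C1OC[C@H](Cc2ccccc2)N1 | starting material
5 | benzyloxyacetyl chloride | ClC(=O)COCc1ccccc1 | starting material
6 | (S)-4-benzyl-3-[(benzyloxy)acetyl]-1,3-oxazolidin-2-one | O=C(COCc1ccccc1)N1[C@@H](Cc2ccccc2)COC1=O | intermediate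
7 | 4-(benzyloxy)benzaldehyde | O=Cc1ccc(OCc2ccccc2)cc1 | starting material
8 | (S)-4-benzyl-3-[(2S,3R)-2-(benzyloxy)-3-[4-(benzyloxy)phenyl]-3-hydroxypropanoyl]-1,3-oxazolidin-2-one | C(c1ccccc1)Oc1ccc([C@@H](O)[C@H](OCc2ccccc2)C(=O)N2[C@@H](Cc3ccccc3)COC2=O)cc1 | intermediate
9 | (2S,3R)-2-(benzyloxy)-3-[4-(benzyloxy)phenyl]-3-hydroxy-N-methoxy-N-methylpropanamide | C(c1ccccc1)Oc1ccc([C@@H](O)[C@H](OCc2ccccc2)C(=O)N(C)OC)cc1 | intermediate
10 | [3,4-bis(benzyloxy)-2-fluorophenyl]magnesium chloride (formed as its LiCl complex) | Cl[Mg]c1ccc(OCc2ccccc2)c(OCc2ccccc2)c1F | intermediate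
11 | (2S,3R)-1-[3,4-bis(benzyloxy)-2-fluorophenyl]-2-(benzyloxy)-3-[4-(benzyloxy)phenyl]-3-hydroxypropan-1-one | C(c1ccccc1)Oc1ccc([C@@H](O)[C@H](OCc2ccccc2)C(=O)c2ccc(OCc3ccccc3)c(OCc3ccccc3)c2F)cc1 | intermediate
12 | (1S,2S,3R)-1-[3,4-bis(benzyloxy)-2-fluorophenyl]-2-(benzyloxy)-3-[4-(benzyloxy)phenyl]propane-1,3-diol | C(c1ccccc1)Oc1ccc([C@@H](O)[C@H](OCc2ccccc2)[C@@H](O)c2ccc(OCc3ccccc3)c(OCc3ccccc3)c2F)cc1 | intermediate
13 | (2R,3R,4S)-3,7,8-tris(benzyloxy)-2-[4-(benzyloxy)phenyl]chroman-4-ol (formed as its potassium alkoxide) | C(c1ccccc1)Oc1ccc([C@H]2Oc3c(ccc(OCc4ccccc4)c3OCc3ccccc3)[C@H](O)[C@H]2OCc2ccccc2)cc1 | intermediate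
14 | (2R,3R,4S)-3,4,7,8-tetrakis(benzyloxy)-2-[4-(benzyloxy)phenyl]chroman | C(c1ccccc1)Oc1ccc([C@H]2Oc3c(ccc(OCc4ccccc4)c3OCc3ccccc3)[C@H](OCc3ccccc3)[C@H]2OCc2ccccc2)cc1 | intermediate
15 | (2R,3R,4S)-3,4,7,8-tetrakis(benzyloxy)-2-[4-(benzyloxy)phenyl]-6-bromochroman | C(c1ccccc1)Oc1ccc([C@H]2Oc3c(cc(Br)c(OCc4ccccc4)c3OCc3ccccc3)[C@H](OCc3ccccc3)[C@H]2OCc2ccccc2)cc1 | intermediate
16 | (E)-4-(benzyloxy)cinnamic acid | OC(=O)/C=C/c1ccc(OCc2ccccc2)cc1 | starting material
17 | (E)-3-[4-(benzyloxy)phenyl]-N-methoxy-N-methylprop-2-enamide | CON(C)C(=O)/C=C/c1ccc(OCc2ccccc2)cc1 | intermediate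
18 | 6-lithio derivative of 14 | C(c1ccccc1)Oc1ccc([C@H]2Oc3c(cc([Li])c(OCc4ccccc4)c3OCc3ccccc3)[C@H](OCc3ccccc3)[C@H]2OCc2ccccc2)cc1 | intermediate
19 | (E)-3-[4-(benzyloxy)phenyl]-1-[(2R,3R,4S)-3,4,7,8-tetrakis(benzyloxy)-2-[4-(benzyloxy)phenyl]chroman-6-yl]prop-2-en-1-one | C(c1ccccc1)Oc1ccc([C@H]2Oc3c(cc(C(=O)/C=C/c4ccc(OCc5ccccc5)cc4)c(OCc4ccccc4)c3OCc3ccccc3)[C@H](OCc3ccccc3)[C@H]2OCc2ccccc2)cc1 | intermediate
20 | [(2R,3S)-3-[4-(benzyloxy)phenyl]oxiran-2-yl][(2R,3R,4S)-3,4,7,8-tetrakis(benzyloxy)-2-[4-(benzyloxy)phenyl]chroman-6-yl]methanone | C(c1ccccc1)Oc1ccc([C@H]2Oc3c(cc(C(=O)[C@@H]4O[C@H]4c4ccc(OCc5ccccc5)cc4)c(OCc4ccccc4)c3OCc3ccccc3)[C@H](OCc3ccccc3)[C@H]2OCc2ccccc2)cc1 | intermediate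
21 | [3,4-bis(benzyloxy)-2-fluorophenyl]lithium | [Li]c1ccc(OCc2ccccc2)c(OCc2ccccc2)c1F | intermediate
22 | lithium (R)-[3,4-bis(benzyloxy)-2-fluorophenyl][(2R,3S)-3-[4-(benzyloxy)phenyl]oxiran-2-yl][(2R,3R,4S)-3,4,7,8-tetrakis(benzyloxy)-2-[4-(benzyloxy)phenyl]chroman-6-yl]methanolate | [Li+].C(c1ccccc1)Oc1ccc([C@H]2Oc3c(cc([C@@]([O-])(c4ccc(OCc5ccccc5)c(OCc5ccccc5)c4F)[C@@H]4O[C@H]4c4ccc(OCc5ccccc5)cc4)c(OCc4ccccc4)c3OCc3ccccc3)[C@H](OCc3ccccc3)[C@H]2OCc2ccccc2)cc1 | intermediate
23 | lithium (S)-[4-(benzyloxy)phenyl][(2S,3R)-3-[3,4-bis(benzyloxy)-2-fluorophenyl]-3-[(2R,3R,4S)-3,4,7,8-tetrakis(benzyloxy)-2-[4-(benzyloxy)phenyl]chroman-6-yl]oxiran-2-yl]methanolate | [Li+].C(c1ccccc1)Oc1ccc([C@H]2Oc3c(cc([C@]4(c5ccc(OCc6ccccc6)c(OCc6ccccc6)c5F)O[C@H]4[C@@H]([O-])c4ccc(OCc5ccccc5)cc4)c(OCc4ccccc4)c3OCc3ccccc3)[C@H](OCc3ccccc3)[C@H]2OCc2ccccc2)cc1 | intermediate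
24 | (1aS,2S,7bS)-4,5-bis(benzyloxy)-2-[4-(benzyloxy)phenyl]-7b-[(2R,3R,4S)-3,4,7,8-tetrakis(benzyloxy)-2-[4-(benzyloxy)phenyl]chroman-6-yl]-1a,7b-dihydro-2H-oxireno[2,3-c]chromene | C(c1ccccc1)Oc1ccc([C@H]2Oc3c(cc([C@@]4(O7)c5ccc(OCc6ccccc6)c(OCc6ccccc6)c5O[C@@H](c5ccc(OCc6ccccc6)cc5)[C@@H]47)c(OCc4ccccc4)c3OCc3ccccc3)[C@H](OCc3ccccc3)[C@H]2OCc2ccccc2)cc1 | intermediate
25 | (2S,3R,4S)-7,8-bis(benzyloxy)-2-[4-(benzyloxy)phenyl]-4-[(2R,3R,4S)-3,4,7,8-tetrakis(benzyloxy)-2-[4-(benzyloxy)phenyl]chroman-6-yl]chroman-3-ol | C(c1ccccc1)Oc1ccc([C@H]2Oc3c(cc([C@@H]4c5ccc(OCc6ccccc6)c(OCc6ccccc6)c5O[C@@H](c5ccc(OCc6ccccc6)cc5)[C@@H]4O)c(OCc4ccccc4)c3OCc3ccccc3)[C@H](OCc3ccccc3)[C@H]2OCc2ccccc2)cc1 | intermediate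
26 | (2S,3R,4R)-2-(4-hydroxyphenyl)-4-[(2R,3R,4S)-3,4,7,8-tetrahydroxy-2-(4-hydroxyphenyl)chroman-6-yl]chromane-3,7,8-triol | Oc1ccc([C@H]2Oc3c(cc([C@@H]4c5ccc(O)c(O)c5O[C@@H](c5ccc(O)cc5)[C@@H]4O)c(O)c3O)[C@H](O)[C@H]2O)cc1 | target

Total step count: 15 steps.
Longest linear sequence: 12 steps (steps 3 to 9 and 11 to 15, from 4 and 5 to 26).

Steps most likely to fail

1. Step 13. The fluoride displacement at the electron-rich ring may stall, or the aryl group may add to the wrong face of the ketone so that the rearranged alkoxide cannot reach C8a. The fallback sets out from 20 and comes back at 24; it replaces fluoride displacement by a palladium-catalysed C–O coupling of an aryl bromide. Commercial 3-bromocatechol is benzylated (BnBr, K2CO3, DMF) to 1,2-bis(benzyloxy)-3-bromobenzene F1. Iodination para to the 1-benzyloxy group (NIS, cat. CF3CO2H, MeCN) should give 1,2-bis(benzyloxy)-3-bromo-4-iodobenzene F2. Iodine–magnesium exchange (i-PrMgCl·LiCl, THF, −40 °C) and addition of the Grignard reagent to 20 in CH2Cl2, where magnesium enforces the chelate, should give the bromo epoxy carbinol (R)-[3,4-bis(benzyloxy)-2-bromophenyl][(2R,3S)-3-[4-(benzyloxy)phenyl]oxiran-2-yl][(2R,3R,4S)-3,4,7,8-tetrakis(benzyloxy)-2-[4-(benzyloxy)phenyl]chroman-6-yl]methanol F3, which is isolated. Deprotonation (NaH, THF) sets up the Payne equilibrium, and Pd(OAc)2 with 2-(di-tert-butylphosphino)-1,1'-binaphthyl and Cs2CO3 in toluene at 80 °C should couple the C2 alkoxide with the aryl bromide to close the pyran ring to 24.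

2. Step 8. The fluoride displacement has no activating group and may be slower than decomposition of the dialkoxide. The fallback sets out from 11 and comes back at 14; it closes the ring while the ketone still activates the fluoride. K2CO3 in DMF at room temperature (short reaction time, to avoid epimerisation at C3') should give the 2,3-cis ketone (2R,3S)-3,7,8-tris(benzyloxy)-2-[4-(benzyloxy)phenyl]chroman-4-one F4. NaBH4 in MeOH/THF should reduce it, mainly to the 4α-ol (2R,3R,4R)-3,7,8-tris(benzyloxy)-2-[4-(benzyloxy)phenyl]chroman-4-ol F5. Both C4' epimers converge in the last operation: BnOH with catalytic BF3·OEt2 (CH2Cl2, −20 °C) exchanges the 4-hydroxyl through the benzylic cation, and benzyl alcohol should enter trans to the axial 3-benzyloxy group to give 14.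

3. Step 14. Hydride may be delivered from the coordinated boron on the same face as the oxygen, or the benzylic cation may undergo a 1,2-hydride shift to the 3-ketone before it is reduced. The fallback sets out from 24 and comes back at 26; it replaces hydride by heterogeneous hydrogenolysis. H2 over Pd/C in EtOAc/MeOH should cleave the benzylic C4–O bond of the oxirane with inversion on the catalyst surface and remove the benzyl ethers in the same operation, giving the target directly. This fallback makes no new compound (F0).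

Further compounds
F1 | step 13 | 1,2-bis(benzyloxy)-3-bromobenzene | Brc1cccc(OCc2ccccc2)c1OCc1ccccc1
F2 | step 13 | 1,2-bis(benzyloxy)-3-bromo-4-iodobenzene | Brc1c(I)ccc(OCc2ccccc2)c1OCc1ccccc1
F3 | step 13 | (R)-[3,4-bis(benzyloxy)-2-bromophenyl][(2R,3S)-3-[4-(benzyloxy)phenyl]oxiran-2-yl][(2R,3R,4S)-3,4,7,8-tetrakis(benzyloxy)-2-[4-(benzyloxy)phenyl]chroman-6-yl]methanol | C(c1ccccc1)Oc1ccc([C@H]2Oc3c(cc([C@@](O)(c4ccc(OCc5ccccc5)c(OCc5ccccc5)c4Br)[C@@H]4O[C@H]4c4ccc(OCc5ccccc5)cc4)c(OCc4ccccc4)c3OCc3ccccc3)[C@H](OCc3ccccc3)[C@H]2OCc2ccccc2)cc1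
F4 | step 8 | (2R,3S)-3,7,8-tris(benzyloxy)-2-[4-(benzyloxy)phenyl]chroman-4-one | C(c1ccccc1)Oc1ccc([C@H]2Oc3c(ccc(OCc4ccccc4)c3OCc3ccccc3)C(=O)[C@H]2OCc2ccccc2)cc1
F5 | step 8 | (2R,3R,4R)-3,7,8-tris(benzyloxy)-2-[4-(benzyloxy)phenyl]chroman-4-ol | C(c1ccccc1)Oc1ccc([C@H]2Oc3c(ccc(OCc4ccccc4)c3OCc3ccccc3)[C@@H](O)[C@H]2OCc2ccccc2)cc1
F0 | step 14 | none | none
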